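# Proposed synthesis of 5-hydroxy-7,8,2',5'-tetramethoxyflavone (7)

## Analysis of the target

- Target 7 is a flavone. It is a 4H-chromen-4-one (benzo ring A, C4a–C8a; pyranone ring C, O1–C4) with a 2,5-dimethoxyphenyl group (ring B) on C2.
- It has no stereocentre. The C2–C1' axis has only one ortho substituent (2'-OMe) facing C3–H and O1, so it rotates freely and the molecule is achiral.
- Ring A is pentasubstituted (C4a acyl, C5 OH, C7 OMe, C8 OMe, C8a O1) and only C6 bears hydrogen, so the first problem is regiochemistry. The 5,7,8 pattern must be obtained free of the 5,6,7 pattern. That isomer arises when a 2,6-dioxygenated aryl ketone closes on either ortho oxygen, or when the pyranone opens and recloses in hot acid (Wessely–Moser rearrangement).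
- The second problem is differentiation. Of five oxygen substituents only the one on C5 is a free OH, and it is chelated to the C4 carbonyl.
- Two kinds of group are sensitive. The para-dioxygenated rings (C5–OH/C8–OMe in ring A, C2'–OMe/C5'–OMe in ring B) can be over-oxidised to quinones, and the pyranone opens in strong base.
- The strategy uses one feature of ring A. C5–OH and C8–OMe stand para, so ring A is a 4-methoxyphenol, and O1 sits on C8a, which is ortho to C8–OMe, meta to C5–OH and next to the acyl-bearing C4a.
- This is the pattern left when a nucleophile adds to the β-carbon of a 2-acyl-p-quinone monoketal and the adduct rearomatises by losing one ketal alkoxy group. The O1–C8a bond can therefore be made from a C–H bond instead of being bought with the arene.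

## Retrosynthetic reasoning

**O1–C8a (7 ⇒ 6 ⇒ 5 ⇒ 4).** The pyranone is cut at O1–C8a, not at O1–C2 as in the classical flavone syntheses.
- Adding the solvent alcohol across C8/C8a of 7 gives dihydrochromenone 6. A retro-oxa-Michael step opens 6 to the acyl quinone monoketal 5. Returning 5 to the phenol level gives diketone 4, whose ring A carries hydrogen at the future C8a.
- Ring A of 4 is only 1,2,4-trioxygenated and comes from a catalogue acetophenone. The oxygen that defines the 5,7,8 pattern is delivered by the side chain to the single electrophilic CH of 5, so the 5,6,7 isomer has no pathway.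
- The phenol that triggers the oxidation reappears as the free 5-OH, so no protecting group and no final demethylation are needed.
- The forward reaction has to oxidise ring A by two electrons in the presence of ring B and of the enolised diketone. It must then close through the enol oxygen faster than the solvent adds, and finally rearomatise.

**C2–C3, flavone numbering (4 ⇒ 3).** The bond between the central CH2 of 4 and the aroyl carbonyl is cut.
- This makes the C-acylation intramolecular, as an acyl migration from the phenol oxygen of ester 3 to the ketone enolate.
- Cutting here keeps both aromatic rings intact as bought. The phenol that the key step needs acts as the temporary carrier of the acyl group.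
- The forward reaction has to release the phenol without letting it condense onto the new diketone.

**Ester C–O (3 ⇒ 1 + 2).** Ester 3 falls into acetophenone 1 and acid chloride 2, both commercial. Compound 1 has a single OH, so the acylation has no selectivity issue.

## Alternatives that were turned down

**Alternative 1:** (textbook) Cut O1–C2 and C2–C3.
- Forward: 2-hydroxy-3,4,6-trimethoxyacetophenone A1 is acylated with 2. Baker–Venkataraman migration gives diketone A2, and acid cyclodehydration gives 5,7,8,2',5'-pentamethoxyflavone A3. A chelating Lewis acid then cleaves the peri 5-OMe to give 7.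
- Turned down: all four ring-A oxygens must be present from the start. A1 is a 1,2,3,5-tetraoxygenated arene, and its preparation depends on telling apart two methoxy groups ortho to the same carbonyl. An error there leads into the 5,6,7 series.
- The 5-OH is carried as OMe and freed at the end, which is a methylate/demethylate detour with five OMe groups exposed to the Lewis acid.
- Acid strong enough to misbehave also opens the way to Wessely–Moser isomerisation.
- The route needs four steps from A1, against three from cheaper materials.

**Alternative 2:** Cut C4–C4a, C3–C4 and O1–C2 at once.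
- Forward: a three-component carbonylative Sonogashira coupling joins 2-iodo-3,5,6-trimethoxyphenol A4 and 2-ethynyl-1,4-dimethoxybenzene A5. Ynone A6 closes 6-endo to A3.
- Turned down: the step is powerful, but the precursor costs more than it saves. A4 needs iodination between OH and OMe of a phenol that offers a second, less hindered and equally activated free position.
- Its C–I bond lies on a very electron-rich ring between two ortho oxygens, so oxidative addition and carbonyl insertion should be slow. Direct, non-carbonylative coupling can then compete.
- A6 can also close 5-exo to the aurone skeleton, and the sequence still ends at A3 with the demethylation to come.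

**Alternative 3:** Cut C2–C1'.
- Forward: a dehydrogenative Pd(II) C–H/C–H coupling joins C2–H of 5,7,8-trimethoxychromone A7 to 1,4-dimethoxybenzene A8, whose four C–H bonds are equivalent. The product is A3.
- Turned down: the symmetry of A8 is attractive, but A7 has to be built from A1. The pyranone therefore costs as much as in Alternative 1 and the coupling is an added step.
- The arene must be used in large excess with a stoichiometric metal oxidant. Palladation at the electron-rich C6–H of ring A or at C3 competes with C2.
- The 5-OMe again has to be cleaved at the end.

Key step: step 3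

Assumption: the target SMILES contains no stereocentre and no configurationally stable axis, so the compound is achiral. The request for a single enantiomer is met without any stereoselective step.

## Route

Step 1
Reactants: 1 1-(2-hydroxy-4,5-dimethoxyphenyl)ethan-1-one (2'-hydroxy-4',5'-dimethoxyacetophenone); 2 2,5-dimethoxybenzoyl chloride
Product: 3 2-acetyl-4,5-dimethoxyphenyl 2,5-dimethoxybenzoate
Conditions: 2 (1.2 equiv), Et3N (1.5 equiv), DMAP (cat.), CH2Cl2, 0 °C → rt
Reagents that add atoms: none
Why: DMAP-catalysed O-acylation of the only OH group of 1; nucleophilic catalysis should overcome the hydrogen bond of the phenol to the acetyl group and the ortho-methoxy hindrance of 2.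

Step 2
Reactants: 3 2-acetyl-4,5-dimethoxyphenyl 2,5-dimethoxybenzoate
Product: 4 1-(2-hydroxy-4,5-dimethoxyphenyl)-3-(2,5-dimethoxyphenyl)propane-1,3-dione
Conditions: t-BuOK (2.2 equiv), THF, 0 °C → rt; then cold 1 M HCl to pH 5
Reagents that add atoms: none
Why: Baker–Venkataraman rearrangement: the methyl ketone enolate attacks the neighbouring aryl ester carbonyl through a six-membered transition state and the phenolate is released, driven by formation of the stabilised diketone enolate. The cold, weakly acidic work-up should keep the freed phenol from condensing onto the diketone.

Step 3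
Reactants: 4 1-(2-hydroxy-4,5-dimethoxyphenyl)-3-(2,5-dimethoxyphenyl)propane-1,3-dione
Product: 7 5-hydroxy-7,8,2',5'-tetramethoxyflavone, via quinone monoketal 5 (not isolated), via dihydrochromenone 6 (not isolated)
Conditions: PhI(OAc)2 (1.0 equiv), MeOH, 0 °C; evaporate; then CSA (cat.), 4 Å MS, CH2Cl2 (dilute), rt
Reagents that add atoms: methanol, CO (supplies the second ketal methoxy group of 5; one of the two ketal methoxy groups leaves again from 6)
Why: Proposed new method: the iodine(III) reagent binds the phenol oxygen of ring A of 4 and methanol enters at the para carbon that already bears OMe, the standard oxidative dearomatization of a 4-methoxyphenol to a p-quinone monoketal, which gives 5. In 5 the ring CH next to the ketal carbon (future C8a) is the β-carbon of an alkylidene-1,3-dicarbonyl unit (ring C=O and side-chain C=O on the same α-carbon), so the enol oxygen of the side chain should add to it in a 6-endo-trig oxa-Michael addition (equally written as an oxa-6π electrocyclization of the O=C–C=C–C=C array), which forms O1–C8a and closes the pyranone ring to give 6. Acid then ionises the ketal of 6 and loss of the C8a proton expels one methoxy group as methanol, so ring A rearomatises with OMe on C8, O1 on C8a and the free OH on C5. The closest known reaction types are the conjugate addition/aromatization of nucleophiles on quinone monoketals, which gives 3-substituted 4-methoxyphenols, and the oxidative cyclization of 2,5-dihydroxybenzophenones to xanthones through aroylquinones; new here is a diketone enol as the oxygen nucleophile, closing a flavone at O1–C8a. Site selectivity: the other enone β-carbon of 5 (future C7) bears OMe and is a deactivated vinylogous ester, and attack by the central carbon of the diketone would need a four-membered ring, so only O-attack at C8a is open. Chemoselectivity: ring B is an acyl-substituted 1,4-dimethoxybenzene without free OH and should be inert to PhI(OAc)2 in methanol, which oxidises phenols by ligand exchange at iodine. The only new stereocentre, C8a of 6, forms as a racemate and is erased in the aromatization. Methanol is removed before the acid is added so that the solvent cannot compete as Michael donor, and only one equivalent of oxidant is used because 7 is again a 4-methoxyphenol.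

## Compound list

1 | 1-(2-hydroxy-4,5-dimethoxyphenyl)ethan-1-one (2'-hydroxy-4',5'-dimethoxyacetophenone) | CC(=O)c1cc(OC)c(OC)cc1O | starting material
2 | 2,5-dimethoxybenzoyl chloride | COc1ccc(OC)c(C(=O)Cl)c1 | starting material
3 | 2-acetyl-4,5-dimethoxyphenyl 2,5-dimethoxybenzoate | COc1ccc(OC)c(C(=O)Oc2cc(OC)c(OC)cc2C(C)=O)c1 | intermediate
4 | 1-(2-hydroxy-4,5-dimethoxyphenyl)-3-(2,5-dimethoxyphenyl)propane-1,3-dione (drawn as the diketo tautomer) | COc1ccc(OC)c(C(=O)CC(=O)c2cc(OC)c(OC)cc2O)c1 | intermediate
5 | 1-(2,5-dimethoxyphenyl)-3-(3,3,4-trimethoxy-6-oxocyclohexa-1,4-dien-1-yl)propane-1,3-dione (acyl p-quinone monoketal, not isolated) | COC1=CC(=O)C(C(=O)CC(=O)c2cc(OC)ccc2OC)=CC1(OC)OC | intermediate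
6 | (±)-2-(2,5-dimethoxyphenyl)-5-hydroxy-7,8,8-trimethoxy-8,8a-dihydro-4H-chromen-4-one (racemic at C8a, not isolated) | COC1=CC(O)=C2C(=O)C=C(c3cc(OC)ccc3OC)OC2C1(OC)OC | intermediate
7 | 5-hydroxy-7,8,2',5'-tetramethoxyflavone [2-(2,5-dimethoxyphenyl)-5-hydroxy-7,8-dimethoxy-4H-chromen-4-one], achiral | COc1ccc(OC)c(-c2cc(=O)c3c(O)cc(OC)c(OC)c3o2)c1 | target

## Step count and risk

Total step count: 3. Longest linear sequence: 3.

**Step 3 (key step, proposed new method).**
- The most likely failure is that ring closure is slower than its competitors. The enol has to leave its hydrogen-bonded chelate and rotate about C3–C4 before its oxygen reaches C8a.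
- Meanwhile residual methanol can add to the same carbon and aromatise irreversibly. Traces of water can hydrolyse the ketal, so that the C8 oxygen loses its methyl group. The acidic central CH2 of a second molecule can add intermolecularly.
- Two further risks lie in the oxidation itself. The iodine(III) reagent may attack the central carbon of the diketone instead of the phenol, and the product phenol may be over-oxidised. A reductive work-up should reverse the over-oxidation.
- The fallback uses known chemistry, sets out from 2 and comes back at 7. 2,6-Dihydroxy-4-methoxyacetophenone F1 is deprotonated with LiHMDS (4 equiv, THF, −78 °C) and C-acylated by 2 to give 1-(2,6-dihydroxy-4-methoxyphenyl)-3-(2,5-dimethoxyphenyl)propane-1,3-dione F2.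
- The two equivalent OH groups of F2 allow only one cyclodehydration product (H2SO4 cat., AcOH, heat), 5-hydroxy-7,2',5'-trimethoxyflavone F3.
- Elbs persulfate oxidation (K2S2O8, aq. KOH/pyridine, rt) attacks para to the 5-OH and gives potassium 2-(2,5-dimethoxyphenyl)-5-hydroxy-7-methoxy-4-oxo-4H-chromen-8-yl sulfate F4. Hot aqueous HCl hydrolyses F4 to 5,8-dihydroxy-7,2',5'-trimethoxyflavone F5.
- One equivalent of Me2SO4 with K2CO3 in acetone methylates the free 8-OH and leaves the chelated 5-OH, giving 7.

**Step 2.**
- The most likely failure is cleavage of the aryl ester by the base or by adventitious hydroxide before the enolate attacks, since the ortho-methoxy group makes the ester carbonyl a poor electrophile.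
- The other danger is premature cyclodehydration through the phenol oxygen during work-up, which would close the pyranone on the wrong side of ring A.
- The fallback sets out from 1 and comes back at 4, keeping the phenol masked until the diketone is in place. BnBr/K2CO3/DMF converts 1 into 1-[2-(benzyloxy)-4,5-dimethoxyphenyl]ethan-1-one F6.
- The lithium enolate of F6 (LiHMDS, THF, −78 °C) is acylated by 2 to give 1-[2-(benzyloxy)-4,5-dimethoxyphenyl]-3-(2,5-dimethoxyphenyl)propane-1,3-dione F7.
- Neutral hydrogenolysis (H2, Pd/C, EtOAc) then frees the phenol of 4 without any acid that could cyclise it.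

**Step 1.**
- The most likely failure is sluggish acylation of the hydrogen-bonded phenol by a hindered acid chloride. The acid chloride would then hydrolyse, and base-induced acyl migration with a second acylation could begin in the same flask.
- The fallback sets out from 1 and 2 and comes back at 4, bypassing 3. Double deprotonation of 1 at OH and CH3 with LiHMDS (3 equiv, THF, −78 °C) and addition of 2 should acylate the more nucleophilic enolate carbon directly. This is an intermolecular Claisen-type acylation in place of O-acylation and migration.

## Further compounds

F1 | step 3 | 2,6-dihydroxy-4-methoxyacetophenone | CC(=O)c1c(O)cc(OC)cc1O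
F2 | step 3 | 1-(2,6-dihydroxy-4-methoxyphenyl)-3-(2,5-dimethoxyphenyl)propane-1,3-dione | COc1ccc(OC)c(C(=O)CC(=O)c2c(O)cc(OC)cc2O)c1
F3 | step 3 | 5-hydroxy-7,2',5'-trimethoxyflavone | COc1ccc(OC)c(-c2cc(=O)c3c(O)cc(OC)cc3o2)c1
F4 | step 3 | potassium 2-(2,5-dimethoxyphenyl)-5-hydroxy-7-methoxy-4-oxo-4H-chromen-8-yl sulfate | COc1ccc(OC)c(-c2cc(=O)c3c(O)cc(OC)c(OS(=O)(=O)[O-])c3o2)c1.[K+]
F5 | step 3 | 5,8-dihydroxy-7,2',5'-trimethoxyflavone | COc1ccc(OC)c(-c2cc(=O)c3c(O)cc(OC)c(O)c3o2)c1
F6 | step 2 | 1-[2-(benzyloxy)-4,5-dimethoxyphenyl]ethan-1-one | CC(=O)c1cc(OC)c(OC)cc1OCc1ccccc1
F7 | step 2 | 1-[2-(benzyloxy)-4,5-dimethoxyphenyl]-3-(2,5-dimethoxyphenyl)propane-1,3-dione | COc1ccc(OC)c(C(=O)CC(=O)c2cc(OC)c(OC)cc2OCc3ccccc3)c1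
F0 | step 1 | none | none
A1 | alternative 1 | 2-hydroxy-3,4,6-trimethoxyacetophenone | CC(=O)c1c(O)c(OC)c(OC)cc1OC
A2 | alternative 1 | 1-(2-hydroxy-3,4,6-trimethoxyphenyl)-3-(2,5-dimethoxyphenyl)propane-1,3-dione | COc1ccc(OC)c(C(=O)CC(=O)c2c(O)c(OC)c(OC)cc2OC)c1
A3 | alternative 1 | 5,7,8,2',5'-pentamethoxyflavone | COc1ccc(OC)c(-c2cc(=O)c3c(OC)cc(OC)c(OC)c3o2)c1
A4 | alternative 2 | 2-iodo-3,5,6-trimethoxyphenol | COc1cc(OC)c(OC)c(O)c1I
A5 | alternative 2 | 2-ethynyl-1,4-dimethoxybenzene | C#Cc1cc(OC)ccc1OC
A6 | alternative 2 | 1-(2-hydroxy-3,4,6-trimethoxyphenyl)-3-(2,5-dimethoxyphenyl)prop-2-yn-1-one | COc1ccc(OC)c(C#CC(=O)c2c(O)c(OC)c(OC)cc2OC)c1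
A7 | alternative 3 | 5,7,8-trimethoxy-4H-chromen-4-one | COc1cc(OC)c(OC)c2occc(=O)c12
A8 | alternative 3 | 1,4-dimethoxybenzene | COc1ccc(OC)cc1
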